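Early times gave me one comparison. The noon and autumn runs differed in impurity, and the autumn run made target more slowly, 19.9% against 26.1% at 1.50 min.

| setting | noon | autumn | flask |
|---|---|---|---|
| substrate | 20 mM | 20 mM | 20 mM |
| partner | 18 mM | 18 mM | 18.0 mM |
| free catalyst | 22 µM | 22 µM | 22 µM |
| impurity | 3.8 µM | 7.6 µM | 3.8 µM |
| remark | the very flask that is asked about, followed so far | run made earlier |  |

| run | time / min | target / % | substrate / % |
|---|---|---|---|
| noon | 0.833 | 16.7 | 84.6 |
| noon | 1.50 | 26.1 | 72.6 |
| noon | 2.50 | 38.8 | 59.0 |
| noon | 3.00 | 44.7 | 55.7 |
| noon | 4.00 | 55.0 | 45.3 |
| autumn | 0.250 | 3.9 | 97.4 |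
| autumn | 0.500 | 6.3 | 94.3 |
| autumn | 0.833 | 12.2 | 87.5 |
| autumn | 1.50 | 19.9 | 76.0 |
| autumn | 3.00 | 38.7 | 62.2 |

(scatter of a reading: 1 percentage point)

* apparent order in partner when 30% of the substrate are converted (percent change of the rate of making target for one percent more partner charged)
* factor on the rate of making target when 30% of the substrate are converted if free catalyst is charged twice over

- what was read earlier has a scatter of 1 percentage point, one standard deviation
- no earlier run changes the charge of free catalyst; that part of a forecast is a guess
- no earlier run changes the charge of partner; that part of a forecast is a guess

I counted turnovers (the turnover number: target made per working catalyst), supposing that each impurity takes one free catalyst for good. The quantity to carry is then the surviving catalyst, the charge of free catalyst less the charge of impurity. With the catalyst charged twice over, the rate factor is the new surviving catalyst over the old, which is two plus impurity over surviving catalyst. The substrate and partner charges do not appear in that ratio, but the impurity charge does: noon's 3.8 µM gives 2.21, and autumn's 7.6 µM gives 2.53.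

So the impurity charge had to be known well. For the flask asked about, the surviving catalyst was 18.2 µM. As a test, turnovers at 1.50 min came to 287 in the noon run and 276 in the autumn run, with 1 percentage point of scatter on each reading.

The forecast put the factor at 2.2 (1.7 to 2.7) and the apparent order in partner at 0.6 (0 to 1.5), reading the impurity as “a poison that stoichiometrically removes catalyst”. My factor matched its factor. No earlier run changed the charge of partner or of catalyst, so both numbers were partly guesses.

The flask gave a factor of 2.21 and an apparent order in partner of 0.55.

    partner + free catalyst → catalyst intermediate A (k = 870 /M/s)
    catalyst intermediate A → by-product + catalyst intermediate B (k = 190 /s)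
    substrate + catalyst intermediate B ⇌ catalyst intermediate C (K = 1400 /M, k = 400 /M/s)
    catalyst intermediate C ⇌ free catalyst + target (K = 0.0120 M, k = 16.0 /s)
    free catalyst + impurity → spent catalyst (k = 1.90 × 10⁶ /M/s)

Spent catalyst stood at 17.3% of the catalyst at 4.00 min, with impurity at 0% of its charge, and the charges give 17.3%. The flask's rate of making target, 2.76 mM/min at 1.75 min when 30% of the substrate was converted, came to 152 /min per surviving catalyst. On the autumn run's 14.4 µM of surviving catalyst, that gave 2.19 mM/min at the same conversion, and the autumn run's target readings from 1.50 min to 3.00 min, an interval whose substrate readings bracket that conversion, gave an average of 2.51 mM/min.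

The readings were generated by integration from invented constants, noise included.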